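With the carbocycle numbered C1 (bearing C7H2OBz), C2 (olefinic CH), C3 (OMe), C4 (OH), C5 (OBz) and C6 (OH), everything rests on opening the C1=C2 double bond to a C2 aldehyde and a C1≡C7 ynamide. The feature exploited is this trisubstituted ring alkene carrying an oxidised C7, flanked by C3–C6, which have the configuration of C2–C5 of D-gluconate. One acid-promoted ynamide–aldehyde metathesis should close the six-membered ring, create the C1=C2 alkene and deliver C7 as an acyl sulfonamide. Its precursor is an open-chain 2-O-methyl-3,4-O-isopropylidene-5-O-silyl aldehydo-heptynose whose alkyne terminus bears N(Me)Ts.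

Key step: step 10

Remark on the chemistry: open-chain compounds are numbered as D-gluconates (chain C1 becomes ring C2, chain C2–C5 become ring C3–C6, chain C6 becomes ring C1, C7 comes from CBr4); ring compounds use the C1–C7 numbering given above.

Step 1
Reactants: 1 D-glucono-1,5-lactone
Product: 2 methyl 3,4:5,6-di-O-isopropylidene-D-gluconate
Conditions: Me2C(OMe)2, MeOH, acetone, TsOH·H2O (cat.), rt
Reagents that add atoms: 2,2-dimethoxypropane, COC(C)(C)OC; methanol, CO
Why: Acid-catalysed lactone methanolysis with concurrent transacetalisation should settle on the 3,4:5,6-diacetonide of the open-chain methyl ester, the preferred pattern for this chain, which leaves only the 2-OH beside the ester free and touches no stereocentre.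

Step 2
Reactants: 2 methyl 3,4:5,6-di-O-isopropylidene-D-gluconate
Product: 3 methyl 3,4:5,6-di-O-isopropylidene-2-O-methyl-D-gluconate
Conditions: MeI, Ag2O, 4 Å MS, MeCN, rt, dark
Reagents that add atoms: iodomethane, CI
Why: Silver-oxide-mediated O-methylation (Purdie methylation) alkylates the single free hydroxyl without generating an ester enolate, so C2 should neither epimerise nor lose the C3 oxygen by beta-elimination.

Step 3
Reactants: 3 methyl 3,4:5,6-di-O-isopropylidene-2-O-methyl-D-gluconate
Product: 4 methyl 3,4-O-isopropylidene-2-O-methyl-D-gluconate (5,6-diol)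
Conditions: AcOH–H2O (3:2), 35 °C, stopped when 3 is consumed
Reagents that add atoms: none
Why: Selective acetal hydrolysis should work because the terminal dioxolane on the primary/secondary diol is cleaved markedly faster under mild aqueous acid than the internal trans-disubstituted dioxolane.

Step 4
Reactants: 4 methyl 3,4-O-isopropylidene-2-O-methyl-D-gluconate
Product: 5 methyl 5,6-bis-O-(tert-butyldimethylsilyl)-3,4-O-isopropylidene-2-O-methyl-D-gluconate
Conditions: TBSOTf, 2,6-lutidine, CH2Cl2, 0 °C
Reagents that add atoms: tert-butyldimethylsilyl trifluoromethanesulfonate, CC(C)(C)[Si](C)(C)OS(=O)(=O)C(F)(F)F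
Why: Silyl ether formation with the silyl triflate and a hindered base caps both hydroxyls rapidly, which also forestalls lactonisation of the 5-OH onto the ester.

Step 5
Reactants: 5 methyl 5,6-bis-O-(tert-butyldimethylsilyl)-3,4-O-isopropylidene-2-O-methyl-D-gluconate
Product: 6 methyl 5-O-(tert-butyldimethylsilyl)-3,4-O-isopropylidene-2-O-methyl-D-gluconate (6-OH free)
Conditions: HF·pyridine, pyridine, THF, 0 °C
Reagents that add atoms: none
Why: Kinetically selective fluoride desilylation should release the unhindered primary silyl ether well before the secondary one, and the pyridine buffer protects the acetonide.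

Step 6
Reactants: 6 methyl 5-O-(tert-butyldimethylsilyl)-3,4-O-isopropylidene-2-O-methyl-D-gluconate
Product: 7 C6 aldehyde (methyl 5-O-TBS-3,4-O-isopropylidene-2-O-methyl-6-oxo-D-gluconate)
Conditions: Dess–Martin periodinane, NaHCO3, CH2Cl2, 0 °C to rt
Reagents that add atoms: none
Why: Dess–Martin oxidation under buffered, non-basic conditions should give the alpha-silyloxy aldehyde without epimerising C5, and the crude aldehyde is carried on directly.

Step 7
Reactants: 7 C6 aldehyde; 8 carbon tetrabromide
Product: 9 1,1-dibromoalkene (methyl 7,7-dibromo-5-O-TBS-6,7-dideoxy-3,4-O-isopropylidene-2-O-methyl-D-gluco-hept-6-enonate)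
Conditions: PPh3, Et3N, CH2Cl2, 0 °C (8 and PPh3 premixed, then 7)
Reagents that add atoms: none
Why: Corey–Fuchs dibromo-olefination (Wittig-type reaction of Ph3P=CBr2 made in the flask) is reliable for alpha-alkoxy aldehydes, and the amine buffer keeps the medium safe for the acetonide and the silyl ether.

Step 8
Reactants: 9 1,1-dibromoalkene; 10 N-methyl-p-toluenesulfonamide
Product: 12 ynamide ester, via (Z)-bromoenamide 11 (not isolated)
Conditions: CuI (12 mol%), MeNHCH2CH2NHMe (18 mol%), Cs2CO3, 1,4-dioxane, 65 °C
Reagents that add atoms: none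
Why: Copper-catalysed Ullmann-type C–N coupling should take place at the less hindered bromide trans to the chain, and carbonate-induced anti-dehydrobromination of the resulting bromoenamide then gives the ynamide directly, under a base too weak to enolise the alpha-methoxy ester.

Step 9
Reactants: 12 ynamide ester
Product: 13 ynamide aldehyde
Conditions: iBu2AlH (1.2 equiv), CH2Cl2, −78 °C; MeOH, then aq. potassium sodium tartrate
Reagents that add atoms: none
Why: Partial ester reduction with the aluminium hydride should stop at the aldehyde because the alpha-methoxy group chelates aluminium and holds the tetrahedral hemiacetal aluminate until work-up, while the sulfonyl ynamide is inert at −78 °C.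

Step 10
Reactants: 13 ynamide aldehyde
Product: 16 cyclohexene N-acylsulfonamide, via keteniminium borate 14 (not isolated), via amino-oxetene 15 (not isolated)
Conditions: BF3·OEt2 (0.5 equiv), 4 Å MS, CH2Cl2, −78 to −20 °C; Et3N quench
Reagents that add atoms: none
Why: BF3 activates the C2 aldehyde and the nucleophilic beta-carbon of the ynamide (C1) adds to it to give keteniminium borate 14, whose boron-bound oxygen closes on the keteniminium carbon C7 to the fused amino-oxetene 15, and 4π electrocyclic opening of 15 gives the C1=C2 alkene and the C7 carbonyl of 16. The closest known reaction type is the Lewis-acid-promoted ring-closing ynamide–carbonyl metathesis that converts formyl-tethered ynamides into cycloalkene carboxamides. The carbocycle closes in a 6-exo mode at both partners (exo-trig at the carbonyl, exo-dig at the alkyne), and the transient four-membered ring closes by exo-dig attack of oxygen on the C7=N+ bond, overall a stepwise [2+2]. No lasting stereocentre is made, since C2 is sp3 only in 14 and 15, C3–C6 are carried unchanged from D-gluconate and the ring fixes the alkene geometry. The step needs regioselectivity (C1, not C7, bonds to C2), secured by the nitrogen polarisation of the alkyne, and chemoselectivity over ionisation of the propargylic C6–O bond and over acetonide loss, secured by the electron-poor N-tosyl group, the poor leaving-group ability of the silyl ether and the low temperature. The trans-dioxolane holds the C3 and C6 arms gauche, as in the product, which should favour closure.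

Step 11
Reactants: 16 cyclohexene N-acylsulfonamide
Product: 18 protected allylic alcohol, via enal 17 (not isolated)
Conditions: iBu2AlH (3 equiv), CH2Cl2, −78 to −40 °C; aq. potassium sodium tartrate
Reagents that add atoms: none
Why: Hydride reduction of the activated N-sulfonyl amide should proceed by 1,2-addition, expulsion of the sulfonamide anion to enal 17 and a second 1,2-reduction, the aluminium hydride favouring carbonyl over conjugate attack.

Step 12
Reactants: 18 protected allylic alcohol; 19 benzoyl chloride
Product: 20 protected C7 benzoate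
Conditions: pyridine, DMAP (cat.), CH2Cl2, 0 °C
Reagents that add atoms: none
Why: Base-mediated O-acylation (Schotten–Baumann-type esterification) of the only free hydroxyl, a primary allylic alcohol, should be clean.

Step 13
Reactants: 20 protected C7 benzoate
Product: 21 C7 monobenzoate triol
Conditions: TFA–H2O (9:1), 0 °C to rt; toluene co-evaporation
Reagents that add atoms: none
Why: Acid-catalysed global deprotection should hydrolyse the strained trans-fused acetonide and cleave the silyl ether in one operation, while the benzoate and the methyl ether are stable and the absence of base excludes acyl migration.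

Step 14
Reactants: 21 C7 monobenzoate triol; 19 benzoyl chloride
Product: 22 target CNP0349013.6
Conditions: Ph2BOCH2CH2NH2 (2-aminoethyl diphenylborinate, 10 mol%), iPr2NEt, MeCN, rt
Reagents that add atoms: none
Why: Borinic-acid-catalysed regioselective acylation should work because the diarylborinate binds only the cis C5/C6 diol as a tetracoordinate borinate and activates its equatorial O5, as at O-3 of galacto-configured pyranosides, while the trans C4-OH and the pseudoaxial allylic C6-OH stay free and the room-temperature conditions spare the C7 benzoate.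

Compound list
1 | D-glucono-1,5-lactone | O=C1[C@H](O)[C@@H](O)[C@H](O)[C@@H](CO)O1 | starting material
2 | methyl 3,4:5,6-di-O-isopropylidene-D-gluconate | COC(=O)[C@H](O)[C@H]1OC(C)(C)O[C@@H]1[C@H]1COC(C)(C)O1 | intermediate
3 | methyl 3,4:5,6-di-O-isopropylidene-2-O-methyl-D-gluconate | COC(=O)[C@H](OC)[C@H]1OC(C)(C)O[C@@H]1[C@H]1COC(C)(C)O1 | intermediate
4 | methyl 3,4-O-isopropylidene-2-O-methyl-D-gluconate (5,6-diol) | COC(=O)[C@H](OC)[C@H]1OC(C)(C)O[C@@H]1[C@H](O)CO | intermediate
5 | methyl 5,6-bis-O-(tert-butyldimethylsilyl)-3,4-O-isopropylidene-2-O-methyl-D-gluconate | COC(=O)[C@H](OC)[C@H]1OC(C)(C)O[C@@H]1[C@H](O[Si](C)(C)C(C)(C)C)CO[Si](C)(C)C(C)(C)C | intermediate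
6 | methyl 5-O-(tert-butyldimethylsilyl)-3,4-O-isopropylidene-2-O-methyl-D-gluconate | COC(=O)[C@H](OC)[C@H]1OC(C)(C)O[C@@H]1[C@H](O[Si](C)(C)C(C)(C)C)CO | intermediate
7 | C6 aldehyde: methyl 5-O-(tert-butyldimethylsilyl)-3,4-O-isopropylidene-2-O-methyl-6-oxo-D-gluconate (D-gluco configuration at C2–C5) | COC(=O)[C@H](OC)[C@H]1OC(C)(C)O[C@@H]1[C@H](O[Si](C)(C)C(C)(C)C)C=O | intermediate
8 | carbon tetrabromide | BrC(Br)(Br)Br | starting material
9 | methyl 7,7-dibromo-5-O-(tert-butyldimethylsilyl)-6,7-dideoxy-3,4-O-isopropylidene-2-O-methyl-D-gluco-hept-6-enonate | COC(=O)[C@H](OC)[C@H]1OC(C)(C)O[C@@H]1[C@H](O[Si](C)(C)C(C)(C)C)C=C(Br)Br | intermediate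
10 | N-methyl-p-toluenesulfonamide | CNS(=O)(=O)c1ccc(C)cc1 | starting material
11 | (Z)-bromoenamide: methyl (Z)-7-bromo-5-O-(tert-butyldimethylsilyl)-6,7-dideoxy-3,4-O-isopropylidene-2-O-methyl-7-[methyl(tosyl)amino]-D-gluco-hept-6-enonate | COC(=O)[C@H](OC)[C@H]1OC(C)(C)O[C@@H]1[C@H](O[Si](C)(C)C(C)(C)C)/C=C(\Br)N(C)S(=O)(=O)c1ccc(C)cc1 | intermediate (not isolated)
12 | ynamide ester: methyl 5-O-(tert-butyldimethylsilyl)-6,7-dideoxy-3,4-O-isopropylidene-2-O-methyl-7-[methyl(tosyl)amino]-D-gluco-hept-6-ynonate | COC(=O)[C@H](OC)[C@H]1OC(C)(C)O[C@@H]1[C@H](O[Si](C)(C)C(C)(C)C)C#CN(C)S(=O)(=O)c1ccc(C)cc1 | intermediate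
13 | ynamide aldehyde: 5-O-(tert-butyldimethylsilyl)-6,7-dideoxy-3,4-O-isopropylidene-2-O-methyl-7-[methyl(tosyl)amino]-aldehydo-D-gluco-hept-6-ynose | O=C[C@H](OC)[C@H]1OC(C)(C)O[C@@H]1[C@H](O[Si](C)(C)C(C)(C)C)C#CN(C)S(=O)(=O)c1ccc(C)cc1 | intermediate
14 | keteniminium trifluoroborate zwitterion (ring closed at C1–C2, C2–O–BF3, C1=C7=N+; C2 transiently sp3, C3–C6 as in 16) | CO[C@H]1C(O[B-](F)(F)F)C(=C=[N+](C)S(=O)(=O)c2ccc(C)cc2)[C@@H](O[Si](C)(C)C(C)(C)C)[C@H]2OC(C)(C)O[C@H]12 | intermediate (not isolated)
15 | fused amino-oxetene (O–C2–C1=C7 four-membered ring on the C1–C2 bond; C3–C6 as in 16) | CO[C@H]1C2OC(N(C)S(=O)(=O)c3ccc(C)cc3)=C2[C@@H](O[Si](C)(C)C(C)(C)C)[C@H]2OC(C)(C)O[C@H]12 | intermediate (not isolated)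
16 | (3S,4R,5S,6R)-6-(tert-butyldimethylsilyloxy)-4,5-(isopropylidenedioxy)-3-methoxy-N-methyl-N-tosylcyclohex-1-ene-1-carboxamide (trans-fused dioxolane) | CO[C@H]1C=C(C(=O)N(C)S(=O)(=O)c2ccc(C)cc2)[C@@H](O[Si](C)(C)C(C)(C)C)[C@H]2OC(C)(C)O[C@H]12 | intermediate
17 | (3S,4R,5S,6R)-6-(tert-butyldimethylsilyloxy)-4,5-(isopropylidenedioxy)-3-methoxycyclohex-1-ene-1-carbaldehyde | CO[C@H]1C=C(C=O)[C@@H](O[Si](C)(C)C(C)(C)C)[C@H]2OC(C)(C)O[C@H]12 | intermediate (not isolated)
18 | [(3S,4R,5S,6R)-6-(tert-butyldimethylsilyloxy)-4,5-(isopropylidenedioxy)-3-methoxycyclohex-1-en-1-yl]methanol | CO[C@H]1C=C(CO)[C@@H](O[Si](C)(C)C(C)(C)C)[C@H]2OC(C)(C)O[C@H]12 | intermediate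
19 | benzoyl chloride | O=C(Cl)c1ccccc1 | starting material
20 | [(3S,4R,5S,6R)-6-(tert-butyldimethylsilyloxy)-4,5-(isopropylidenedioxy)-3-methoxycyclohex-1-en-1-yl]methyl benzoate | CO[C@H]1C=C(COC(=O)c2ccccc2)[C@@H](O[Si](C)(C)C(C)(C)C)[C@H]2OC(C)(C)O[C@H]12 | intermediate
21 | [(3S,4S,5R,6R)-4,5,6-trihydroxy-3-methoxycyclohex-1-en-1-yl]methyl benzoate | CO[C@H]1C=C(COC(=O)c2ccccc2)[C@@H](O)[C@@H](O)[C@@H]1O | intermediate
22 | CNP0349013.6: [(3S,4R,5R,6R)-5-(benzoyloxy)-4,6-dihydroxy-3-methoxycyclohex-1-en-1-yl]methyl benzoate (3-OMe/4-OH trans, 4-OH/5-OBz trans, 5-OBz/6-OH cis) | CO[C@H]1C=C(COC(=O)c2ccccc2)[C@@H](O)[C@@H](OC(=O)c2ccccc2)[C@@H]1O | target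

Total step count: 14
Longest linear sequence: 14 steps, from 1 to 22

Steps most likely to fail

Step 10. Lewis-acid ionisation of the propargylic C6–O bond, opening of the acetonide or adventitious hydration of the ynamide may outrun formation of the C1–C2 bond. The fallback sets out from 13 and closes the same bond by ruthenium carbene chemistry under neutral conditions. Wittig methylenation of the aldehyde (Ph3P=CH2, THF, −78 to 0 °C) should give the ene–ynamide F1. Ring-closing enyne metathesis (second-generation Grubbs catalyst (H2IMes)(PCy3)Cl2Ru=CHPh, ethylene, toluene, 80 °C) should then give the ring diene with an exocyclic N-sulfonyl enamide F2. Ozonolysis of the more electron-rich exocyclic C7=CH2 bond (O3, CH2Cl2, −78 °C, then Me2S) would come back to the route at 16.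

Step 8. Carbon–nitrogen coupling at the hindered vinylic bromide beside the silyloxy-bearing C5 may be slow, and prolonged heating with carbonate could then epimerise C2. The fallback sets out from 7 and leaves 9 out. Ohira–Bestmann homologation (dimethyl (1-diazo-2-oxopropyl)phosphonate, K2CO3, MeOH, 0 °C) should give the terminal alkyne F3. Bromination (N-bromosuccinimide, AgNO3 cat., acetone, rt) should give the bromoalkyne F4. Copper-catalysed alkynyl amidation with 10 at the unhindered sp carbon (CuSO4·5H2O, 1,10-phenanthroline, K3PO4, toluene, 70 °C) would rejoin the route at 12.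

Step 14. Regiocontrol may erode, with acylation spreading to the C4 hydroxyl or to two hydroxyls if the half-chair cis-diol binds boron poorly. The fallback sets out from 21 and replaces catalyst control by protecting-group control.
- Acetonation (2,2-dimethoxypropane, pyridinium p-toluenesulfonate, acetone) should tie only the cis C5/C6 diol as the cis-fused acetonide F5.
- The free O4 is then masked as the levulinate F6 (levulinic acid, N,N'-diisopropylcarbodiimide, DMAP, CH2Cl2).
- Aqueous acetic acid (50 °C) should release the 5,6-diol F7.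
- Low-temperature benzoylation with 19 (pyridine, CH2Cl2, −40 °C) should take the equatorial O5 in preference to the pseudoaxial allylic O6 and give the 4-O-levulinoyl 5-O-benzoate F8.
- Hydrazine acetate (pyridine–AcOH, rt) removes the levulinate and returns to the route at 22.

Further compounds
F1 | step 10 | ene–ynamide (C1 vinyl in place of the aldehyde of 13, D-gluco configuration retained) | C=C[C@H](OC)[C@H]1OC(C)(C)O[C@@H]1[C@H](O[Si](C)(C)C(C)(C)C)C#CN(C)S(=O)(=O)c1ccc(C)cc1
F2 | step 10 | ring diene with exocyclic C7(=CH2)N(Me)Ts on C1 (C3–C6 as in 16) | CO[C@H]1C=C(C(=C)N(C)S(=O)(=O)c2ccc(C)cc2)[C@@H](O[Si](C)(C)C(C)(C)C)[C@H]2OC(C)(C)O[C@H]12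
F3 | step 8 | terminal alkyne: methyl 5-O-(tert-butyldimethylsilyl)-6,7-dideoxy-3,4-O-isopropylidene-2-O-methyl-D-gluco-hept-6-ynonate | COC(=O)[C@H](OC)[C@H]1OC(C)(C)O[C@@H]1[C@H](O[Si](C)(C)C(C)(C)C)C#C
F4 | step 8 | bromoalkyne: 7-bromo derivative of the terminal alkyne | COC(=O)[C@H](OC)[C@H]1OC(C)(C)O[C@@H]1[C@H](O[Si](C)(C)C(C)(C)C)C#CBr
F5 | step 14 | cis-fused 5,6-O-isopropylidene derivative of 21 (4-OH free) | CO[C@H]1C=C(COC(=O)c2ccccc2)[C@H]2OC(C)(C)O[C@H]2[C@@H]1O
F6 | step 14 | 4-O-levulinoyl-5,6-O-isopropylidene derivative of 21 | CO[C@H]1C=C(COC(=O)c2ccccc2)[C@H]2OC(C)(C)O[C@H]2[C@@H]1OC(=O)CCC(C)=O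
F7 | step 14 | 4-O-levulinoyl derivative of 21 (5,6-diol free) | CO[C@H]1C=C(COC(=O)c2ccccc2)[C@@H](O)[C@@H](O)[C@@H]1OC(=O)CCC(C)=O
F8 | step 14 | 4-O-levulinoyl derivative of 22 (5-O-benzoate, 6-OH free) | CO[C@H]1C=C(COC(=O)c2ccccc2)[C@@H](O)[C@@H](OC(=O)c2ccccc2)[C@@H]1OC(=O)CCC(C)=O
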